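**Retrosynthetic overview**

1. Last bond: the aryl allyl ether, made by Mitsunobu coupling of purchased 7-hydroxy-8-methoxycoumarin (the benzopyranone rings are never built) with an allylic alcohol that already carries the finished lactone.
2. Key disconnection: the γ-butyrolactone (numbered O1, C2(=O), C3(OH)(CH3), C4H2, C5H), the only ring the route has to make, is cut at C3–C4 and at O1–C5 and rebuilt in one pot as a formal (3+2) annulation of a C3–C2–O1 unit with a C4–C5 unit.
3. Enabling feature: O1–C2(=O)–C3(OH)(CH3) is a lactic acid unit. It is nucleophilic at C3 (enolate of the cis lactic acid/pivalaldehyde dioxolanone, a temporary ring that relays the lactate stereocentre) and then at O1 (carboxylate). C4 and C5 are vicinal sp3 carbons that can both carry leaving groups as an enantiopure 1,2-cyclic sulfate (second temporary ring; its C–O centre is inverted to give C5).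
4. The cyclic sulfate comes from (S)-glycidol: acetylide opening, Negishi carboalumination/hydroxymethylation (sets the E trisubstituted alkene), protecting-group exchange, sulfinylation/oxidation.
5. Ring order: dioxolanone and cyclic sulfate (both temporary) → lactone (key step, both temporary rings consumed) → attachment of the preformed coumarin.

Key step: step 8

Assumption: 7-hydroxy-8-methoxycoumarin is taken as a purchasable catalogue compound; the coumarin is attached after the key step so that no enolate or hydroxide ever meets the coumarin lactone.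

**Route**

Step 1
Reactants: 1 (S)-lactic acid; 2 pivalaldehyde
Product: 3 (2S,5S)-2-tert-butyl-5-methyl-1,3-dioxolan-4-one
Conditions: cat. TsOH·H2O, cat. H2SO4, pentane, reflux, Dean–Stark; recrystallisation (pentane/Et2O, −78 °C)
Reagents that add atoms: none
Why: Acid-catalysed acetalisation under thermodynamic control should favour the cis isomer, which is purified by low-temperature crystallisation; the lactate stereocentre is untouched and directs the new acetal centre (template for self-regeneration of stereocentres).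

Step 2
Reactants: 4 (S)-glycidol
Product: 5 (R)-pent-4-yne-1,2-diol
Conditions: HC≡CLi·H2N(CH2)2NH2 (3 equiv), DMSO, 0 °C → rt; then H2O
Reagents that add atoms: lithium acetylide–ethylenediamine complex, [Li+].[C-]#C.NCCN
Why: SN2 opening of the epoxide at its unsubstituted carbon by acetylide leaves the stereocentre untouched (the Payne rearrangement of the glycidol alkoxide is degenerate), the descriptor changing from S to R only through CIP priorities.

Step 3
Reactants: 5 (R)-pent-4-yne-1,2-diol
Product: 6 (4R)-4,5-bis[(tert-butyldimethylsilyl)oxy]pent-1-yne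
Conditions: TBSCl (2.4 equiv), imidazole, DMF, 0 °C → rt
Reagents that add atoms: tert-butyldimethylsilyl chloride, CC(C)(C)[Si](C)(C)Cl
Why: Standard bis-silylation gives ethers that tolerate trimethylaluminium and butyllithium in the next step.

Step 4
Reactants: 6 (4R)-4,5-bis[(tert-butyldimethylsilyl)oxy]pent-1-yne
Product: 9 (2E,5R)-5,6-bis[(tert-butyldimethylsilyl)oxy]-3-methylhex-2-en-1-ol, via alkenyldimethylalane 7 (not isolated), via lithium alkenylaluminate 8 (not isolated)
Conditions: Me3Al (3 equiv), Cp2ZrCl2 (0.25 equiv), CH2Cl2, 0 °C → rt; concentrate; n-BuLi (1 equiv), THF, −78 °C; (CH2O)n, −78 °C → rt; aq. Rochelle salt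
Reagents that add atoms: trimethylaluminium, C[Al](C)C (the methyl group; Al in 7 and 8); paraformaldehyde as formaldehyde, C=O (the CH2O unit); n-butyllithium, [Li]CCCC (butyl and Li appear only in 8)
Why: Negishi carboalumination adds Me–Al syn across the terminal alkyne with methyl on the internal carbon, and hydroxymethylation of the aluminate occurs with retention at the alkenyl carbon, so the E trisubstituted allylic alcohol should result.

Step 5
Reactants: 9 (2E,5R)-5,6-bis[(tert-butyldimethylsilyl)oxy]-3-methylhex-2-en-1-ol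
Product: 10 (2E,5R)-5,6-bis[(tert-butyldimethylsilyl)oxy]-1-[(tert-butyldiphenylsilyl)oxy]-3-methylhex-2-ene
Conditions: TBDPSCl, imidazole, CH2Cl2, 0 °C → rt
Reagents that add atoms: tert-butyl(chloro)diphenylsilane, CC(C)(C)[Si](Cl)(c1ccccc1)c1ccccc1
Why: Silylation of the primary allylic alcohol installs a group far more acid-stable than TBS, which allows the diol to be freed selectively.

Step 6
Reactants: 10 (2E,5R)-5,6-bis[(tert-butyldimethylsilyl)oxy]-1-[(tert-butyldiphenylsilyl)oxy]-3-methylhex-2-ene
Product: 11 (2R,4E)-6-[(tert-butyldiphenylsilyl)oxy]-4-methylhex-4-ene-1,2-diol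
Conditions: CSA (0.2 equiv), MeOH/CH2Cl2 1:1, 0 °C → rt
Reagents that add atoms: none
Why: Acid-catalysed methanolysis should remove both TBS ethers much faster than the primary TBDPS ether, in line with the known order of acid lability of silyl ethers.

Step 7
Reactants: 11 (2R,4E)-6-[(tert-butyldiphenylsilyl)oxy]-4-methylhex-4-ene-1,2-diol
Product: 13 (4R)-4-[(2E)-4-[(tert-butyldiphenylsilyl)oxy]-2-methylbut-2-en-1-yl]-1,3,2-dioxathiolane 2,2-dioxide, via cyclic sulfite 12 (not isolated)
Conditions: SOCl2, Et3N, CH2Cl2, 0 °C; then RuCl3·xH2O (0.1 mol %), NaIO4 (1.5 equiv), MeCN/H2O, 0 °C, 10 min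
Reagents that add atoms: thionyl chloride, O=S(Cl)Cl (the S=O unit); sodium periodate, [Na+].[O-]I(=O)(=O)=O (the second S=O oxygen)
Why: Two-stage cyclic sulfate synthesis (sulfinylation, then RuO4-catalysed S(IV)→S(VI) oxidation) touches no C–O bond, so the R centre is retained, and at very low Ru loading the sulfite oxidation should outrun attack on the alkene.

Step 8
Reactants: 3 (2S,5S)-2-tert-butyl-5-methyl-1,3-dioxolan-4-one (1.3 equiv); 13 (4R)-4-[(2E)-4-[(tert-butyldiphenylsilyl)oxy]-2-methylbut-2-en-1-yl]-1,3,2-dioxathiolane 2,2-dioxide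
Product: 17 (3R,5S)-5-[(2E)-4-[(tert-butyldiphenylsilyl)oxy]-2-methylbut-2-en-1-yl]-3-hydroxy-3-methyloxolan-2-one, via lithium enolate 14 (not isolated), via lithium alkyl sulfate 15 (not isolated), via dilithium carboxylate sulfate 16 (not isolated)
Conditions: LDA (1.25 equiv), THF, −78 °C; 13, THF/DMPU, −78 → −30 °C; then LiOH·H2O (2 equiv), H2O, 0 °C → rt, then 60 °C; aq. KHSO4 to pH 3
Reagents that add atoms: lithium hydroxide, [Li+].[OH-] (its oxygen becomes one of the two carboxyl oxygens of the lactone; Li in 16); lithium diisopropylamide, CC(C)[N-]C(C)C.[Li+] (Li of 14–16 only)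
Why: Proposed new method: a formal (3+2) annulation in which enolate 14 opens cyclic sulfate 13 at its primary carbon by SN2 (forming C3–C4), after which hydroxide unmasks the dioxolanone of 15 as a carboxylate (releasing pivalaldehyde and the tertiary hydroxyl), and this carboxylate in 16 expels the secondary sulfate monoester at carbon in a 5-exo-tet SN2 closure of the lactone (forming O1–C5). The closest known reaction types are the double displacement of 1,2-cyclic sulfates by malonate anions (cyclopropanes) or amidines (imidazolines), the alkylation of this dioxolanone enolate with reactive halides, and the lactonisation of γ-sulfonyloxy carboxylates with inversion. The quaternary centre C3 (R) is set by approach of the electrophile to the enolate face anti to the tert-butyl group of the acetal centre, which amounts to replacing the lactate hydrogen with retention; C5 (S) is not created but relayed, by inversion of the (4R) C–O centre of 13. The step needs C- over O-alkylation and primary over secondary attack on the cyclic sulfate (secured by the ester enolate and the steric bias of the monosubstituted ring), and C–O rather than S–O cleavage of the sulfate monoester (secured by keeping the medium non-acidic, where alkyl sulfate monoesters resist hydrolysis, until ring closure is complete; brief acidification at the end only recloses any lactone opened by excess base).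

Step 9
Reactants: 17 (3R,5S)-5-[(2E)-4-[(tert-butyldiphenylsilyl)oxy]-2-methylbut-2-en-1-yl]-3-hydroxy-3-methyloxolan-2-one
Product: 18 (3R,5S)-3-hydroxy-5-[(2E)-4-hydroxy-2-methylbut-2-en-1-yl]-3-methyloxolan-2-one
Conditions: HF·pyridine, pyridine, THF, 0 °C → rt
Reagents that add atoms: none
Why: Buffered fluoride desilylation is non-basic and should leave the lactone, the tertiary alcohol and both stereocentres untouched.

Step 10
Reactants: 18 (3R,5S)-3-hydroxy-5-[(2E)-4-hydroxy-2-methylbut-2-en-1-yl]-3-methyloxolan-2-one; 19 7-hydroxy-8-methoxycoumarin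
Product: 20 7-{[(2E)-4-[(2S,4R)-4-hydroxy-4-methyl-5-oxooxolan-2-yl]-3-methylbut-2-en-1-yl]oxy}-8-methoxy-2H-chromen-2-one
Conditions: PPh3, DIAD, THF, 0 °C → rt
Reagents that add atoms: none
Why: Mitsunobu etherification, in which the acidic 7-hydroxycoumarin should displace the activated primary allylic alcohol by SN2 without changing the alkene geometry, the tertiary alcohol being inert.

**Compound list**

1 | (S)-lactic acid | C[C@H](O)C(=O)O | starting material
2 | pivalaldehyde | CC(C)(C)C=O | starting material
3 | (2S,5S)-2-tert-butyl-5-methyl-1,3-dioxolan-4-one (cis) | C[C@@H]1O[C@H](C(C)(C)C)OC1=O | intermediate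
4 | (S)-glycidol | OC[C@H]1CO1 | starting material
5 | (R)-pent-4-yne-1,2-diol | OC[C@H](O)CC#C | intermediate
6 | (4R)-4,5-bis[(tert-butyldimethylsilyl)oxy]pent-1-yne | C#CC[C@H](CO[Si](C)(C)C(C)(C)C)O[Si](C)(C)C(C)(C)C | intermediate
7 | alkenyldimethylalane (not isolated): [(1E,4R)-4,5-bis[(tert-butyldimethylsilyl)oxy]-2-methylpent-1-en-1-yl]dimethylalane | C[Al](C)/C=C(\C)C[C@H](CO[Si](C)(C)C(C)(C)C)O[Si](C)(C)C(C)(C)C | intermediate
8 | lithium alkenylaluminate (not isolated): lithium butyl[(1E,4R)-4,5-bis[(tert-butyldimethylsilyl)oxy]-2-methylpent-1-en-1-yl]dimethylaluminate | [Li+].CCCC[Al-](C)(C)/C=C(\C)C[C@H](CO[Si](C)(C)C(C)(C)C)O[Si](C)(C)C(C)(C)C | intermediate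
9 | (2E,5R)-5,6-bis[(tert-butyldimethylsilyl)oxy]-3-methylhex-2-en-1-ol | OC/C=C(\C)C[C@H](CO[Si](C)(C)C(C)(C)C)O[Si](C)(C)C(C)(C)C | intermediate
10 | (2E,5R)-5,6-bis[(tert-butyldimethylsilyl)oxy]-1-[(tert-butyldiphenylsilyl)oxy]-3-methylhex-2-ene | CC(C)(C)[Si](c1ccccc1)(c1ccccc1)OC/C=C(\C)C[C@H](CO[Si](C)(C)C(C)(C)C)O[Si](C)(C)C(C)(C)C | intermediate
11 | (2R,4E)-6-[(tert-butyldiphenylsilyl)oxy]-4-methylhex-4-ene-1,2-diol | CC(C)(C)[Si](c1ccccc1)(c1ccccc1)OC/C=C(\C)C[C@H](CO)O | intermediate
12 | cyclic sulfite (not isolated, both S-epimers): (4R)-4-[(2E)-4-[(tert-butyldiphenylsilyl)oxy]-2-methylbut-2-en-1-yl]-1,3,2-dioxathiolane 2-oxide | CC(C)(C)[Si](c1ccccc1)(c1ccccc1)OC/C=C(\C)C[C@@H]1COS(=O)O1 | intermediate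
13 | (4R)-4-[(2E)-4-[(tert-butyldiphenylsilyl)oxy]-2-methylbut-2-en-1-yl]-1,3,2-dioxathiolane 2,2-dioxide | CC(C)(C)[Si](c1ccccc1)(c1ccccc1)OC/C=C(\C)C[C@@H]1COS(=O)(=O)O1 | intermediate
14 | lithium enolate (not isolated): lithium (2S)-2-tert-butyl-5-methyl-1,3-dioxol-4-olate | [Li+].CC1=C([O-])O[C@@H](C(C)(C)C)O1 | intermediate
15 | lithium alkyl sulfate (not isolated): lithium (2R,4E)-1-[(2S,4R)-2-tert-butyl-4-methyl-5-oxo-1,3-dioxolan-4-yl]-6-[(tert-butyldiphenylsilyl)oxy]-4-methylhex-4-en-2-yl sulfate | [Li+].C[C@]1(C[C@@H](C/C(C)=C/CO[Si](c2ccccc2)(c2ccccc2)C(C)(C)C)OS(=O)(=O)[O-])O[C@H](C(C)(C)C)OC1=O | intermediate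
16 | dilithium carboxylate sulfate (not isolated): dilithium (2R,4R,6E)-8-[(tert-butyldiphenylsilyl)oxy]-2-hydroxy-2,6-dimethyl-4-(sulfonatooxy)oct-6-enoate | [Li+].[Li+].CC(C)(C)[Si](c1ccccc1)(c1ccccc1)OC/C=C(\C)C[C@H](C[C@@](C)(O)C(=O)[O-])OS(=O)(=O)[O-] | intermediate
17 | (3R,5S)-5-[(2E)-4-[(tert-butyldiphenylsilyl)oxy]-2-methylbut-2-en-1-yl]-3-hydroxy-3-methyloxolan-2-one | CC(C)(C)[Si](c1ccccc1)(c1ccccc1)OC/C=C(\C)C[C@H]1C[C@@](C)(O)C(=O)O1 | intermediate
18 | (3R,5S)-3-hydroxy-5-[(2E)-4-hydroxy-2-methylbut-2-en-1-yl]-3-methyloxolan-2-one | OC/C=C(\C)C[C@H]1C[C@@](C)(O)C(=O)O1 | intermediate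
19 | 7-hydroxy-8-methoxycoumarin | COc1c(O)ccc2ccc(=O)oc12 | starting material
20 | 7-{[(2E)-4-[(2S,4R)-4-hydroxy-4-methyl-5-oxooxolan-2-yl]-3-methylbut-2-en-1-yl]oxy}-8-methoxy-2H-chromen-2-one (CNP0356189.1) | COc1c(OC/C=C(\C)C[C@H]2C[C@@](C)(O)C(=O)O2)ccc2ccc(=O)oc12 | target

**Step count and risks**

Total steps: 10. Longest linear sequence: 9 (steps 2–10, from (S)-glycidol); step 1 is a one-step side branch.

Steps most likely to fail:

Step 8 (labelled step). The second displacement may stall: the carboxylate may fail to expel the secondary sulfate at carbon, so that on acidification S–O hydrolysis with retention takes over and the C5 epimer forms. A lesser risk is slow C-alkylation, because the enolate decomposes above about −30 °C. The fallback uses known chemistry (deliberate retention, then inversion), sets out from 3 and 13 and returns at 17. The alkylation is run as above (LDA, THF, −78 °C, then 13) and followed by the standard acidic hydrolysis of the sulfate monoester (cat. H2SO4, 1 equiv H2O, THF, rt). The freed (R)-hydroxyl should then transacylate the dioxolanone and give the C5-epimeric lactone (3R,5R)-5-[(2E)-4-[(tert-butyldiphenylsilyl)oxy]-2-methylbut-2-en-1-yl]-3-hydroxy-3-methyloxolan-2-one F1. Aminolysis with dimethylaluminium dimethylamide (Me3Al, Me2NH, CH2Cl2, 0 °C → rt) should open it to the dihydroxy amide (2R,4R,6E)-8-[(tert-butyldiphenylsilyl)oxy]-2,4-dihydroxy-N,N,2,6-tetramethyloct-6-enamide F2. Selective mesylation of the secondary hydroxyl (MsCl, Et3N, CH2Cl2, −20 °C) should give the mesylate (2R,4R,6E)-8-[(tert-butyldiphenylsilyl)oxy]-1-(dimethylamino)-2-hydroxy-2,6-dimethyl-1-oxooct-6-en-4-yl methanesulfonate F3. On warming, F3 should cyclise through the amide oxygen with inversion (5-exo-tet) to an iminium lactone, which aqueous work-up hydrolyses to 17.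

Step 7. Over-oxidation: RuO4 may attack the electron-rich trisubstituted alkene competitively with the sulfite. The fallback sets out from 11 and returns at 13. It replaces the sulfinylation/oxidation sequence by direct, non-oxidative transfer of the SO2 unit to the dialkoxide (NaH, THF, −20 °C, then 1,1'-sulfonyldiimidazole, −20 °C → 0 °C), so that no oxidant meets the alkene; it makes no new compound (F0).

Step 4. The alkenyl–aluminium bond may be lost by protonolysis, or transfer to formaldehyde may be incomplete, which would give the 1,1-disubstituted alkene in place of 9. The fallback sets out from alane 7 and returns at 9. Iodinolysis (I2, THF, −30 °C) should give the vinyl iodide (1E,4R)-4,5-bis[(tert-butyldimethylsilyl)oxy]-1-iodo-2-methylpent-1-ene F4, which is isolated. Stille coupling with (tributylstannyl)methanol (Pd(PPh3)4, toluene, 80 °C) then introduces the CH2OH carbon with retention of alkene geometry.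

Further compounds
F1 | step 8 | (3R,5R)-5-[(2E)-4-[(tert-butyldiphenylsilyl)oxy]-2-methylbut-2-en-1-yl]-3-hydroxy-3-methyloxolan-2-one | CC(C)(C)[Si](c1ccccc1)(c1ccccc1)OC/C=C(\C)C[C@@H]1C[C@@](C)(O)C(=O)O1
F2 | step 8 | (2R,4R,6E)-8-[(tert-butyldiphenylsilyl)oxy]-2,4-dihydroxy-N,N,2,6-tetramethyloct-6-enamide | CC(C)(C)[Si](c1ccccc1)(c1ccccc1)OC/C=C(\C)C[C@@H](O)C[C@@](C)(O)C(=O)N(C)C
F3 | step 8 | (2R,4R,6E)-8-[(tert-butyldiphenylsilyl)oxy]-1-(dimethylamino)-2-hydroxy-2,6-dimethyl-1-oxooct-6-en-4-yl methanesulfonate | CC(C)(C)[Si](c1ccccc1)(c1ccccc1)OC/C=C(\C)C[C@@H](OS(C)(=O)=O)C[C@@](C)(O)C(=O)N(C)C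
F0 | step 7 | none | none
F4 | step 4 | (1E,4R)-4,5-bis[(tert-butyldimethylsilyl)oxy]-1-iodo-2-methylpent-1-ene | I/C=C(\C)C[C@H](CO[Si](C)(C)C(C)(C)C)O[Si](C)(C)C(C)(C)C
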